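**Assumptions (one line):** ent-kaurane numbering is used throughout; target = (4R,5R,8S,9S,10R,11R,13S,15R); 4-bromocyclopentene is taken as purchasable; the carvone-enolate aldol in step 2 is assumed to go cis to the isopropenyl group (axial attack) – if the opposite sense were found, (R)-carvone would be used instead.

## Retrosynthetic overview

1. Guidongnin ⇐ Luche reduction of the 15-oxo-16-ene ⇐ intramolecular aldol of the δ-lactone enolate (C8) onto an α-methylene aldehyde (C15), closing ring D.
2. Ring C ⇐ photochemical acyl-radical hydroacylation (C9–C11) of a prochiral dialdehyde onto the α,β-unsaturated spiro-δ-lactone (sets C9 and C13); C11 then set by L-Selectride.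
3. Spiro-δ-lactone (C9–C10 bond, quaternary C10) ⇐ Ti/photoredox epoxide-radical Giese addition and lactonisation of a ring-A spiro-epoxide with a 2-substituted acrylate.
4. Ring-A cis-γ-lactone ⇐ (S)-carvone: C4 by reductive aldol, isopropenyl then deleted, C5 by photodeconjugation.
5. Ring order: A (bought) → γ-lactone → spiro-δ-lactone → C → D. (S)-Carvone is the only chiral input.

## Route

**Step 1**
Reactants: 1, (S)-(+)-carvone
Product: 2, (5S,6R)-2,6-dimethyl-5-(prop-1-en-2-yl)cyclohex-2-en-1-one (trans-6-methylcarvone)
Conditions: LDA, THF, −78 °C; MeI, −78 → 0 °C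
Reagents that add atoms: iodomethane, CI
Why: Kinetic α′-enolate alkylation; the methyl (future C20) enters anti to the adjacent isopropenyl group, and this centre is erased in step 4.

**Step 2**
Reactants: 2
Product: 3, (2S,5S,6R)-2-[(tert-butyldimethylsilyloxy)methyl]-2,6-dimethyl-5-(prop-1-en-2-yl)cyclohexan-1-one
Conditions: L-Selectride, THF, −78 °C; CH2O (gas), −78 °C; then TBSOTf, 2,6-lutidine, −78 → 0 °C
Reagents that add atoms: formaldehyde, C=O; TBSOTf, CC(C)(C)[Si](C)(C)OS(=O)(=O)C(F)(F)F
Why: Conjugate reduction/aldol (reductive aldol): the regiodefined enolate is attacked axially by CH2O, cis to the isopropenyl group (same sense as base-mediated Robinson annulation of dihydrocarvone), which sets the quaternary centre that becomes C4; a moderate dr is expected and the minor isomer is removed.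

**Step 3**
Reactants: 3
Product: 4, (2S,6R)-2-[(tert-butyldimethylsilyloxy)methyl]-2,6-dimethylcyclohexan-1-one
Conditions: O3, MeOH, −78 °C; then FeSO4·7H2O, PhSH, −78 °C → rt
Reagents that add atoms: none (H from PhSH)
Why: Hydrodealkenylation (ozonolysis to the α-methoxy hydroperoxide, Fe(II)-induced β-scission, H-atom transfer from thiol) removes the isopropenyl control element after it has set C4; the quaternary centre is untouched.

**Step 4**
Reactants: 4
Product: 5, (6S)-6-[(tert-butyldimethylsilyloxy)methyl]-2,6-dimethylcyclohex-1-en-1-yl triflate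
Conditions: KHMDS, THF, −78 → 0 °C; PhNTf2
Reagents that add atoms: N-phenyl-bis(trifluoromethanesulfonimide), O=S(=O)(N(c1ccccc1)S(=O)(=O)C(F)(F)F)C(F)(F)F
Why: Enol triflate formation; only one α-position is enolisable, so the tetrasubstituted triflate forms regiospecifically (as for 2,2,6-trimethylcyclohexanone).

**Step 5**
Reactants: 5
Product: 6, (3aR)-3a,7-dimethyl-3a,4,5,6-tetrahydro-2-benzofuran-1(3H)-one
Conditions: Pd(OAc)2, dppf, CO (1 atm), Et3N, MeOH/DMF, 70 °C; then p-TsOH·H2O, MeOH, 40 °C
Reagents that add atoms: carbon monoxide, [C-]#[O+]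
Why: Pd-catalysed methoxycarbonylation of the vinyl triflate installs C6; acid removes the TBS group and the C19 hydroxyl closes the γ-lactone (6,19-lactone).

**Step 6**
Reactants: 6
Product: 7, (3aR,7aS)-3a-methyl-7-methylidenehexahydro-2-benzofuran-1(3H)-one (cis-fused)
Conditions: hν (254 nm, quartz), MeCN, 2,6-lutidine (cat.), 0 °C
Reagents that add atoms: none
Why: Photodeconjugation: the excited lactone carbonyl abstracts a γ-H from the C20 methyl (which is cis to C=O), and the dienol is protonated at C5 to give only the cis-fused lactone, setting C5 and leaving the C10=C20 exocyclic alkene.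

**Step 7**
Reactants: 7
Product: 8, spiro-epoxide of 7 at C10/C20 (both epoxide epimers; C4, C5 as in 7)
Conditions: m-CPBA, NaHCO3, CH2Cl2, 0 °C
Reagents that add atoms: m-CPBA, OOC(=O)c1cccc(Cl)c1
Why: Prilezhaev epoxidation of the 1,1-disubstituted alkene; the epoxide configuration is irrelevant because C10 becomes a radical in step 9.

**Step 8** (side chain)
Reactants: 9, 4-bromocyclopentene; 10, ethyl 2-(bromomethyl)acrylate
Product: 11, ethyl 2-(cyclopent-3-en-1-ylmethyl)prop-2-enoate
Conditions: 9, Mg, THF; then CuI (10 mol %), 10, −40 → 0 °C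
Reagents that add atoms: none (both reactants listed)
Why: Cu-catalysed SN2′ allylic substitution of the Grignard reagent; the achiral cyclopentene is a masked, symmetric dialdehyde carrying C11–C16.

**Step 9**
Reactants: 8; 11
Product: 12, spiro-bis-lactone: the ring-A cis-γ-lactone spiro-fused at C10 (R) to a δ-valerolactone (C20–O–C7) bearing the cyclopent-3-enylmethyl group at C8 (C8 epimers)
Conditions: Cp2TiCl2 (10 mol %), 4CzIPN (2 mol %), Hantzsch ester, collidine·HCl, 11 (3 equiv), THF, blue LEDs, rt; then PPTS, PhMe, 80 °C
Reagents that add atoms: none (H from Hantzsch ester; EtOH lost)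
Why: Photoredox-turned-over titanocene(III) epoxide homolysis (Nugent–RajanBabu) gives the tertiary C10 radical, which adds to the acrylate (Giese) on the face anti to the C5–C6 lactone bond, fixing quaternary C10 with C9 trans to C6; the C20 alkoxide then lactonises.

**Step 10**
Reactants: 12
Product: 13, the C8=C9 unsaturated spiro-δ-lactone (5,6-dihydro-2H-pyran-2-one) with the side chain on C8
Conditions: LDA, THF, −78 °C; PhSeBr; then NaIO4, NaHCO3, THF/MeOH/H2O, rt
Reagents that add atoms: none (selenium is lost)
Why: α-Selenation of the less hindered δ-lactone enolate (C5–H is flanked by two quaternary carbons) and selenoxide syn-elimination toward the ring C9–H give the endocyclic enoate.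

**Step 11**
Reactants: 13
Product: 14, dialdehyde: as 13 with the C8 substituent CH2–CH(CH2CHO)2
Conditions: O3, CH2Cl2/MeOH, Sudan III indicator, −78 °C; Me2S
Reagents that add atoms: ozone, [O-][O+]=O
Why: Chemoselective ozonolysis of the electron-rich cyclopentene over the electron-poor conjugated C8=C9 unmasks two identical CH2CHO arms on prochiral C13.

**Step 12**
Reactants: 14
Product: 15, tricyclic keto-aldehyde: ring C closed (C9–C11), 11-oxo, CH2CHO at C13 trans to C10, δ-lactone trans-fused at C8 (major)
Conditions: (n-Bu4N)4W10O32 (TBADT, 4 mol %), MeCN (0.01 M), 390 nm LEDs, rt, Ar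
Reagents that add atoms: none (isomerisation)
Why: Proposed new method: excited decatungstate abstracts a formyl H from one of the two arms; the nucleophilic acyl radical adds 6-endo to C9 (β-carbon of the unsaturated lactone) on the face anti to the C5 side of ring A, through a chair with the spectator CH2CHO arm and C10 both equatorial (sets C9 and C13), and back-HAT to the C8 radical closes the redox-neutral cycle so the second aldehyde survives; closest known chemistry is intermolecular decatungstate hydroacylation of electron-poor alkenes and 6-endo acyl-radical cyclisation, here applied intramolecularly and group-selectively to a dialdehyde on a hindered α-alkyl enoate.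

**Step 13**
Reactants: 15
Product: 16, 11-hydroxy aldehyde (11-OH cis to C10, i.e. 11R; aldehyde arm retained)
Conditions: LiN(OMe)Me (1.1 equiv), THF, −78 °C; then L-Selectride, −78 °C; AcOH, aq. NH4Cl
Reagents that add atoms: none (hydride only)
Why: The aldehyde is masked in situ as its α-amino alkoxide; L-Selectride then attacks the 2-substituted cyclohexanone equatorially to give the axial alcohol cis to the bulky C10 substituent, which is the C11 configuration of the target.

**Step 14**
Reactants: 16
Product: 17, α-methylene aldehyde (C16=C17 installed next to the C15 aldehyde)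
Conditions: aq. CH2O (37 %), pyrrolidine (10 mol %), propionic acid (10 mol %), i-PrOH, 45 °C
Reagents that add atoms: formaldehyde, C=O
Why: Organocatalytic α-methylenation (enamine Mannich/elimination) is selective for the aldehyde; the 11-OH is trans to this arm, so no lactol or oxa-Michael product can form.

**Step 15**
Reactants: 17
Product: 18, tetracyclic aldol product = guidongnin as a mixture of C15 epimers
Conditions: LiHMDS (2.5 equiv), THF, −78 → −40 °C; AcOH quench at −78 °C
Reagents that add atoms: none
Why: Intramolecular aldol: the δ-lactone enolate (C8) can reach the non-enolisable enal carbonyl only on the face carrying the C13 arm, which closes the bicyclo[3.2.1]octane and fixes quaternary C8 (C7 cis to C10); the C15 configuration is not controlled here and is reset in steps 16–17.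

**Step 16**
Reactants: 18
Product: 19, 15-oxo enone (15-dehydroguidongnin)
Conditions: MnO2 (excess), CH2Cl2, rt
Reagents that add atoms: none
Why: MnO2 oxidises only the allylic C15 alcohol (the C11 alcohol is not allylic), converging both C15 epimers.

**Step 17**
Reactants: 19
Product: 20, guidongnin
Conditions: NaBH4, CeCl3·7H2O, MeOH, −78 °C
Reagents that add atoms: none (hydride only)
Why: Luche 1,2-reduction: hydride attacks the bicyclo[3.2.1]octenone from the exo face (the endo face is screened by the three-carbon bridge and axial H11), giving the endo 15-OH cis to C9 (15R); the lactones and exocyclic alkene are untouched.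

## Compound list

1 | (S)-(+)-carvone | CC1=CC[C@@H](CC1=O)C(C)=C | starting material
2 | (5S,6R)-trans-6-methylcarvone | CC1=CC[C@H](C(C)=C)[C@@H](C)C1=O | intermediate
3 | (2S,5S,6R)-2-(TBSOCH2)-2,6-dimethyl-5-isopropenylcyclohexanone | C[C@@]1(CO[Si](C)(C)C(C)(C)C)CC[C@H](C(C)=C)[C@@H](C)C1=O | intermediate
4 | (2S,6R)-2-(TBSOCH2)-2,6-dimethylcyclohexanone | C[C@@]1(CO[Si](C)(C)C(C)(C)C)CCC[C@@H](C)C1=O | intermediate
5 | (6S)-enol triflate | C[C@@]1(CO[Si](C)(C)C(C)(C)C)CCCC(C)=C1OS(=O)(=O)C(F)(F)F | intermediate
6 | (3aR)-3a,7-dimethyl-3a,4,5,6-tetrahydro-2-benzofuran-1(3H)-one | C[C@]12COC(=O)C1=C(C)CCC2 | intermediate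
7 | (3aR,7aS)-3a-methyl-7-methylidenehexahydro-2-benzofuran-1(3H)-one | C=C1CCC[C@@]2(C)COC(=O)[C@H]21 | intermediate
8 | C10/C20 spiro-epoxide of 7 (epoxide epimers) | C1OC12CCC[C@@]3(C)COC(=O)[C@H]32 | intermediate
9 | 4-bromocyclopentene | BrC1CC=CC1 | starting material
10 | ethyl 2-(bromomethyl)acrylate | C=C(CBr)C(=O)OCC | starting material
11 | ethyl 2-(cyclopent-3-en-1-ylmethyl)acrylate | C=C(CC1CC=CC1)C(=O)OCC | intermediate
12 | saturated spiro-bis-lactone (C8 epimers) | O=C1OC[C@]2(CCC[C@@]3(C)COC(=O)[C@H]32)CC1CC1CC=CC1 | intermediate
13 | C8=C9 unsaturated spiro-bis-lactone | O=C1OC[C@]2(CCC[C@@]3(C)COC(=O)[C@H]32)C=C1CC1CC=CC1 | intermediate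
14 | prochiral dialdehyde | O=C1OC[C@]2(CCC[C@@]3(C)COC(=O)[C@H]32)C=C1CC(CC=O)CC=O | intermediate
15 | tricyclic 11-keto aldehyde | O=CC[C@@H]1CC(=O)[C@H]2[C@@]3(CCC[C@@]4(C)COC(=O)[C@H]43)COC(=O)[C@@H]2C1 | intermediate
16 | tricyclic 11-hydroxy aldehyde | O=CC[C@@H]1C[C@@H](O)[C@H]2[C@@]3(CCC[C@@]4(C)COC(=O)[C@H]43)COC(=O)[C@@H]2C1 | intermediate
17 | tricyclic α-methylene aldehyde | C=C(C=O)[C@@H]1C[C@@H](O)[C@H]2[C@@]3(CCC[C@@]4(C)COC(=O)[C@H]43)COC(=O)[C@@H]2C1 | intermediate
18 | guidongnin, C15 epimer mixture | C=C1[C@@H]2C[C@@H](O)[C@H]3[C@@]4(CCC[C@@]5(C)COC(=O)[C@H]54)COC(=O)[C@]3(C2)C1O | intermediate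
19 | 15-oxo enone | C=C1[C@@H]2C[C@@H](O)[C@H]3[C@@]4(CCC[C@@]5(C)COC(=O)[C@H]54)COC(=O)[C@]3(C2)C1=O | intermediate
20 | guidongnin | C=C1[C@@H]2C[C@@H](O)[C@H]3[C@@]4(CCC[C@@]5(C)COC(=O)[C@H]54)COC(=O)[C@]3(C2)[C@@H]1O | target

## Totals and risks

Total steps: 17. Longest linear sequence: 16 (steps 1–7, 9–17).

Steps most likely to fail:

1. **Step 12 (proposed new hydroacylation).** The acyl radical must add to a β-carbon next to the spiro quaternary centre before decarbonylation or unproductive HAT. Fallback (known chemistry): intramolecular Stetter reaction of 14 with an achiral thiazolium/triazolium NHC catalyst and base, which gives the same keto-aldehyde 15 by acyl-anion conjugate addition.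
2. **Step 15 (aldol ring-D closure).** A weakly acidic, hindered lactone C–H must be enolised in the presence of an enal and a free alkoxide. Fallback: reduce the enal to the allylic alcohol, form the allylic carbonate, and close C8–C15 by Pd(0)-catalysed intramolecular Tsuji–Trost alkylation of the lactone enolate; then install the 15-OH by SeO2/TBHP allylic oxidation and correct its configuration with the same MnO2/Luche pair.
3. **Step 10 (regioselective dehydrogenation).** Selenoxide elimination may give the exocyclic C8=C14 alkylidene lactone instead of the endocyclic C8=C9 isomer. Fallback: place the alkene during C9–C10 bond formation by running step 9 with the β-phenylthio (or β-phenylsulfonyl) analogue of acrylate 11, so that radical addition is followed by β-elimination and 13 is formed directly.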